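Whatever the time, what has left the two substrates stands as product. In west the left-handed substrate had lost less, 16 percentage points, than the left-handed product read, 21%, so the right-handed substrate feeds it, and I took the two hands as staying equal.

| flask | left-handed substrate | right-handed substrate | solid reagent | remark | time |
|---|---|---|---|---|---|
| west | 0.25 M | 0.25 M | 1.1 M | run made earlier |  |
| south | 0.38 M | 0.38 M | 1.1 M | run made earlier |  |
| north | 0.50 M | 0.50 M | 2.2 M | run made earlier |  |
| flask | 0.50 M | 0.50 M | 1.10 M |  | 3.0 h |

| run | time / h | left-handed product / % | left-handed substrate / % |
|---|---|---|---|
| west | 0.667 | 4 | 47 |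
| west | 1.33 | 7 | 43 |
| west | 2.00 | 17 | 39 |
| west | 2.50 | 20 | 35 |
| west | 3.00 | 21 | 34 |
| south | 0.667 | 2 | 47 |
| south | 1.33 | 6 | 42 |
| south | 2.00 | 16 | 36 |
| south | 2.50 | 18 | 37 |
| south | 3.00 | 23 | 33 |
| north | 0.667 | 4 | 47 |
| north | 1.33 | 9 | 45 |
| north | 2.00 | 14 | 40 |
| north | 2.50 | 18 | 37 |
| north | 3.00 | 21 | 35 |

(readings scatter by 1.5 percentage points)

1. the left-handed product standing at 3.0 h, as a percentage of the left-handed substrate and right-handed substrate together charged
2. concentration of partner in solution at 3.0 h, in percent of saturation

- partner is single-handed; left-handed substrate and right-handed substrate are mirror images of each other, charged as a racemate, each of them at the stated concentration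
- given per volume of solution although it is solid: solid reagent
- at the start none of the solid reagent is in solution
- partner is what solid reagent becomes in solution
- the handed part of partner does not stay in what it makes, so the products of the two hands are mirror images too

Dividing the rate of left-handed product by the rate of substrate loss removes time, so I pooled the last readings of west, south and north:

f = c(left-handed product) / [c(charged) − c(left-handed substrate) − c(right-handed substrate)] = 67.7%

This left share reads as a selectivity factor of 2.10, and y is f times the substrate lost.

The flask carries more substrate per solid than any earlier run, so I expected its partner to stand no higher and its percentage lost to be no greater. Their mean loss gives the upper bound: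

y ≤ f × mean loss = 21.7%

West and south share the flask's solid, and more substrate should remove at least the same molarity. West gives 10.8%, and south tightens this:

y ≥ f × south's molarity lost / flask's charge = 17.5%

The forecast lay inside, at 20%, with partner at 88%: “Dissolution may lag slightly”. The flask gave 21.4%, with partner at 78.7% of saturation.

    partner + left-handed substrate → left-handed product (k = 0.0105 L mol⁻¹ min⁻¹)
    solid reagent ⇌ partner, rate k2*(cs2 - [partner]) while solid is left; crystals form when [partner] > cs2 (solubility = 0.440 M, k = 0.0222 min⁻¹)
    partner + right-handed substrate → right-handed product (k = 0.00524 L mol⁻¹ min⁻¹)
    left-handed substrate ⇌ right-handed substrate (k = 0.791 min⁻¹)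

The flask was not at rest at 3.00 h: each substrate stood at 33.9%, and f on that loss gives 21.7%. The neighbour with 0.28 M of solid reagent held 40.6% of each substrate, where f gives 12.8% against its 12.6%. At 30.0 h the flask's substrates fall to 1.77% each, and f gives 65.3% against 64.3%, a further 43 points of left-handed product, with solid reagent at 0% and partner still at 0.135 M.

(The earlier runs and the new flask are calculated for an exercise; noise was put on by code.)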